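The route rests on cutting the C2–C3 bond of the dihydrofuran ring (O1, C2, C3, C3a, C7a). The precursor is a diaryl ketone hydrazone whose ring B carries an ortho 2,4-bis(methoxymethoxy)benzyl ether. Oxidation gives a diaryldiazomethane, and a chiral dirhodium carboxylate turns C3 into a donor/donor carbene that inserts into the hydridic benzylic O–CH2 hydrogen at C2, 1,5 to it: ring and C3 stereocentre form in one operation. C2, expected cis from the insertion, is then funnelled to trans during the acidic global deprotection through the reversibly formed, oxygen-stabilised C2 benzylic cation. The stilbene is attached by a Heck coupling after the carbene step.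

Key step: step 8

Remark: the sense of induction of Rh2(PTAD)4 on this carbene is to be established in a first screen; the route is written for the catalyst enantiomer that delivers (3S).

Step 1
Reactants: 1 3,5-dihydroxybenzaldehyde
Product: 2 3,5-bis(methoxymethoxy)benzaldehyde
Conditions: MOMCl, i-Pr2NEt, CH2Cl2, 0 °C → rt
Reagents that add atoms: chloromethyl methyl ether, COCCl
Why: Williamson-type O-alkylation of both unhindered phenols by the reactive α-chloro ether (MOM protection), with no stereocentre involved.

Step 2
Reactants: 3 2,4-dihydroxybenzaldehyde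
Product: 4 2,4-bis(methoxymethoxy)benzaldehyde
Conditions: NaH, MOMCl, DMF, 0 °C → rt
Reagents that add atoms: chloromethyl methyl ether, COCCl
Why: Irreversible deprotonation with NaH breaks the hydrogen bond between the 2-hydroxyl and the aldehyde, so both phenoxides undergo Williamson-type alkylation (MOM protection).

Step 3
Reactants: 4 2,4-bis(methoxymethoxy)benzaldehyde
Product: 5 [2,4-bis(methoxymethoxy)phenyl]methanol
Conditions: NaBH4, MeOH, 0 °C
Reagents that add atoms: none
Why: Borohydride reduction of an aryl aldehyde to the benzylic alcohol, to which the MOM acetals are inert.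

Step 4
Reactants: 6 1-bromo-3,5-difluorobenzene; 2 3,5-bis(methoxymethoxy)benzaldehyde
Product: 8 rac-(4-bromo-2,6-difluorophenyl)[3,5-bis(methoxymethoxy)phenyl]methanol, via (4-bromo-2,6-difluorophenyl)lithium 7 (not isolated)
Conditions: LiN(i-Pr)2, THF, −78 °C; then 2, −78 → −40 °C; aq NH4Cl
Reagents that add atoms: none
Why: Directed ortho-metalation removes the C–H flanked by both fluorines without bromine–lithium exchange, and the aryllithium (kept cold to avoid aryne formation) adds 1,2 to the aldehyde; the carbinol stereocentre forms racemic and is erased in step 5.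

Step 5
Reactants: 8 rac-(4-bromo-2,6-difluorophenyl)[3,5-bis(methoxymethoxy)phenyl]methanol
Product: 9 (4-bromo-2,6-difluorophenyl)[3,5-bis(methoxymethoxy)phenyl]methanone
Conditions: Dess–Martin periodinane, CH2Cl2, rt
Reagents that add atoms: none
Why: Dess–Martin oxidation of the secondary diaryl carbinol to the ketone under near-neutral conditions that spare the MOM acetals and the aryl halides.

Step 6
Reactants: 9 (4-bromo-2,6-difluorophenyl)[3,5-bis(methoxymethoxy)phenyl]methanone; 5 [2,4-bis(methoxymethoxy)phenyl]methanol
Product: 11 {4-bromo-2-tert-butoxy-6-[[2,4-bis(methoxymethoxy)phenyl]methoxy]phenyl}[3,5-bis(methoxymethoxy)phenyl]methanone, via (4-bromo-2-tert-butoxy-6-fluorophenyl) ketone 10 (not isolated)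
Conditions: KOt-Bu (1.0 equiv), THF, −20 → 0 °C; then 5/NaH (preformed alkoxide), THF–DMF, rt → 50 °C
Reagents that add atoms: potassium tert-butoxide, CC(C)(C)[O-].[K+]
Why: Two sequential SNAr displacements of the ketone-activated ortho fluorides, in which the bulky tert-butoxide stops at mono-substitution because the first alkoxy group deactivates the ring, the primary benzylic alkoxide then takes the second fluoride, and the para bromide is a far poorer SNAr leaving group.

Step 7
Reactants: 11 {4-bromo-2-tert-butoxy-6-[[2,4-bis(methoxymethoxy)phenyl]methoxy]phenyl}[3,5-bis(methoxymethoxy)phenyl]methanone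
Product: 12 hydrazone of 11 (E/Z mixture, inconsequential)
Conditions: N2H4·H2O (large excess), AcOH (cat.), n-BuOH, 110 °C, sealed tube
Reagents that add atoms: hydrazine (as the monohydrate), NN
Why: Acid-catalysed condensation of hydrazine with the diaryl ketone (hydrazone formation), where the small α-effect nucleophile in large excess should overcome the flanking ortho alkoxy groups and suppress azine formation.

Step 8
Reactants: 12 hydrazone of 11
Product: 15 (2R,3S)-6-bromo-4-tert-butoxy-2-[2,4-bis(methoxymethoxy)phenyl]-3-[3,5-bis(methoxymethoxy)phenyl]-2,3-dihydro-1-benzofuran (2,3-cis), via diaryldiazomethane 13 (not isolated), via rhodium carbene 14 (not isolated)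
Conditions: MnO2, CH2Cl2, 0 °C, filtration; then slow addition to Rh2(PTAD)4 (1 mol %, the antipode that gives the 3S product), CH2Cl2, −20 °C → rt
Reagents that add atoms: none
Why: MnO2 dehydrogenates the hydrazone to diaryldiazomethane 13, which the dirhodium tetracarboxylate decomposes with loss of N2 to the donor/donor carbene 14 centred on the future C3. The electrophilic carbene carbon takes the hydridic benzylic ether hydrogen of the OCH2Ar group through a five-centre transition state and the C3–C2 bond forms as rhodium departs, so two carbons that are both electrophilic in the ketone/benzyl ether precursor are joined by polarity reversal at C3. The closest known reaction type is the enantioselective intramolecular C–H insertion of donor/donor rhodium carbenes into benzylic ether C–H bonds, which gives 2,3-diaryl-2,3-dihydrobenzofurans. The dihydrofuran ring (O1, C2, C3, C3a, C7a) closes by 1,5-insertion, in the stepwise limit a 5-endo-trig collapse of the rhodium-bound benzylic carbanion onto the oxocarbenium ion. C3 is set by the chiral pocket of the four PTAD carboxylates, which select one face of the carbene, and C2 is set relative to C3 by the compact cyclic transition state, which is expected to place the two aryl groups cis under kinetic control; C2 is corrected in step 10. The step needs site selectivity for the single OCH2Ar hydrogen pair, secured by the tert-butyl ether on the other ortho oxygen (no C–H alpha to oxygen), by MOM acetal hydrogens that lie outside 1,5 reach, and by the absence of any alkene until step 9.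

Step 9
Reactants: 15 (2R,3S)-6-bromo-4-tert-butoxy-2-[2,4-bis(methoxymethoxy)phenyl]-3-[3,5-bis(methoxymethoxy)phenyl]-2,3-dihydro-1-benzofuran; 16 4-acetoxy-3-methoxystyrene
Product: 17 4-[(E)-2-[(2R,3S)-4-tert-butoxy-2-[2,4-bis(methoxymethoxy)phenyl]-3-[3,5-bis(methoxymethoxy)phenyl]-2,3-dihydro-1-benzofuran-6-yl]ethenyl]-2-methoxyphenyl acetate
Conditions: Pd(OAc)2 (5 mol %), P(o-tol)3, Et3N, DMF, 90 °C
Reagents that add atoms: none
Why: Mizoroki–Heck reaction in which zerovalent palladium inserts into the aryl C–Br bond, syn-carbopalladation at the terminal styrene carbon and syn-β-hydride elimination give the E-stilbene, and the non-acidic medium leaves both ring stereocentres untouched.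

Step 10
Reactants: 17 4-[(E)-2-[(2R,3S)-4-tert-butoxy-2-[2,4-bis(methoxymethoxy)phenyl]-3-[3,5-bis(methoxymethoxy)phenyl]-2,3-dihydro-1-benzofuran-6-yl]ethenyl]-2-methoxyphenyl acetate
Product: 18 (2S,3S)-2-(2,4-dihydroxyphenyl)-3-(3,5-dihydroxyphenyl)-6-[(E)-2-(4-hydroxy-3-methoxyphenyl)ethenyl]-2,3-dihydro-1-benzofuran-4-ol (target)
Conditions: 3 M HCl, MeOH/THF (1:1), 45 °C, argon, dilute, continued until the cis isomer is consumed
Reagents that add atoms: none
Why: Acid-catalysed acetal cleavage (four MOM ethers), SN1 cleavage of the aryl tert-butyl ether and acid methanolysis of the aryl acetate free the six phenols, while the same acid reversibly ionises the C2–O1 bond to the ortho/para-oxygen-stabilised benzylic cation, whose re-closure under thermodynamic control places the C2 aryl trans to the C3 aryl, so the kinetic (2R,3S) ring should converge on (2S,3S) with C3 untouched (stereoconvergent epimerisation).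

Compound list
1 | 3,5-dihydroxybenzaldehyde (commercial) | O=Cc1cc(O)cc(O)c1 | starting material
2 | 3,5-bis(methoxymethoxy)benzaldehyde | COCOc1cc(C=O)cc(OCOC)c1 | intermediate
3 | 2,4-dihydroxybenzaldehyde (commercial) | O=Cc1ccc(O)cc1O | starting material
4 | 2,4-bis(methoxymethoxy)benzaldehyde | COCOc1ccc(C=O)c(OCOC)c1 | intermediate
5 | [2,4-bis(methoxymethoxy)phenyl]methanol | COCOc1ccc(CO)c(OCOC)c1 | intermediate
6 | 1-bromo-3,5-difluorobenzene (commercial) | Fc1cc(Br)cc(F)c1 | starting material
7 | (4-bromo-2,6-difluorophenyl)lithium | [Li]c1c(F)cc(Br)cc1F | intermediate (not isolated)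
8 | rac-(4-bromo-2,6-difluorophenyl)[3,5-bis(methoxymethoxy)phenyl]methanol | COCOc1cc(cc(OCOC)c1)C(O)c1c(F)cc(Br)cc1F | intermediate
9 | (4-bromo-2,6-difluorophenyl)[3,5-bis(methoxymethoxy)phenyl]methanone | COCOc1cc(cc(OCOC)c1)C(=O)c1c(F)cc(Br)cc1F | intermediate
10 | (4-bromo-2-tert-butoxy-6-fluorophenyl)[3,5-bis(methoxymethoxy)phenyl]methanone | COCOc1cc(cc(OCOC)c1)C(=O)c1c(F)cc(Br)cc1OC(C)(C)C | intermediate (not isolated)
11 | {4-bromo-2-tert-butoxy-6-[[2,4-bis(methoxymethoxy)phenyl]methoxy]phenyl}[3,5-bis(methoxymethoxy)phenyl]methanone | COCOc1cc(cc(OCOC)c1)C(=O)c1c(OCc2ccc(OCOC)cc2OCOC)cc(Br)cc1OC(C)(C)C | intermediate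
12 | hydrazone of 11 | COCOc1cc(cc(OCOC)c1)C(=NN)c1c(OCc2ccc(OCOC)cc2OCOC)cc(Br)cc1OC(C)(C)C | intermediate
13 | diaryldiazomethane derived from 12 | COCOc1cc(cc(OCOC)c1)C(=[N+]=[N-])c1c(OCc2ccc(OCOC)cc2OCOC)cc(Br)cc1OC(C)(C)C | intermediate (not isolated)
14 | rhodium carbene derived from 13 (carbene carbon on one rhodium of the Rh2(PTAD)4 core, carboxylate ligands not drawn) | COCOc1cc(cc(OCOC)c1)C(=[Rh])c1c(OCc2ccc(OCOC)cc2OCOC)cc(Br)cc1OC(C)(C)C | intermediate (not isolated)
15 | (2R,3S)-6-bromo-4-tert-butoxy-2-[2,4-bis(methoxymethoxy)phenyl]-3-[3,5-bis(methoxymethoxy)phenyl]-2,3-dihydro-1-benzofuran | Brc1cc(OC(C)(C)C)c2c(c1)O[C@@H](c1ccc(OCOC)cc1OCOC)[C@H]2c1cc(OCOC)cc(OCOC)c1 | intermediate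
16 | 4-acetoxy-3-methoxystyrene (2-methoxy-4-vinylphenyl acetate, commercial) | C=Cc1ccc(OC(C)=O)c(OC)c1 | starting material
17 | 4-[(E)-2-[(2R,3S)-4-tert-butoxy-2-[2,4-bis(methoxymethoxy)phenyl]-3-[3,5-bis(methoxymethoxy)phenyl]-2,3-dihydro-1-benzofuran-6-yl]ethenyl]-2-methoxyphenyl acetate | COc1cc(/C=C/c2cc(OC(C)(C)C)c3c(c2)O[C@@H](c2ccc(OCOC)cc2OCOC)[C@H]3c2cc(OCOC)cc(OCOC)c2)ccc1OC(C)=O | intermediate
18 | (2S,3S)-2-(2,4-dihydroxyphenyl)-3-(3,5-dihydroxyphenyl)-6-[(E)-2-(4-hydroxy-3-methoxyphenyl)ethenyl]-2,3-dihydro-1-benzofuran-4-ol | COc1cc(/C=C/c2cc(O)c3c(c2)O[C@H](c2ccc(O)cc2O)[C@H]3c2cc(O)cc(O)c2)ccc1O | target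

Total step count: 10. Longest linear sequence: 8 steps (steps 1, 4, 5, 6, 7, 8, 9, 10).

Steps most likely to fail

1. Step 8. The chiral carboxylate pocket may discriminate poorly between the two faces of a carbene whose ring B is substituted at both ortho positions, leaving C3 with insufficient enantiomeric purity. Coupling of diazo compound and carbene to the azine is the second concern and is countered by slow addition at high dilution. The fallback moves stereocontrol from catalysis to resolution. Setting out from 12, the same MnO2 oxidation followed by achiral Rh2(OAc)4 in CH2Cl2 should give the cis-dihydrobenzofuran as the racemate. This is 15 together with its mirror image, (2S,3R)-6-bromo-4-tert-butoxy-2-[2,4-bis(methoxymethoxy)phenyl]-3-[3,5-bis(methoxymethoxy)phenyl]-2,3-dihydro-1-benzofuran F1. Preparative chromatography on an amylose tris(3,5-dimethylphenylcarbamate) chiral stationary phase should separate the two, and the route is rejoined at 15.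

2. Step 7. The condensation may stall because the two ortho alkoxy groups of ring B shield the carbonyl carbon, and forcing temperatures may divert material to the azine. The fallback sets out from 11. Sc(OTf)3-catalysed condensation with 1,2-bis(tert-butyldimethylsilyl)hydrazine in CH2Cl2 at rt is driven by silanol formation and is effective on hindered ketones. It should give the N-(tert-butyldimethylsilyl)hydrazone of 11 F2. Oxidation of this with (difluoroiodo)benzene and 2-chloropyridine at −78 °C should give diazo compound 13 directly. The route is rejoined at 13, which enters the rhodium stage of step 8.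

3. Step 10. The electron-rich stilbene may be lost to acid-induced hydration, cyclisation or oligomerisation (protonation of the alkene, or capture of the cations and quinone methides set free) before deprotection and C2 equilibration are complete. The fallback removes the alkene from the acid step and sets out from 15. The same acid treatment (3 M HCl, MeOH/THF, 45 °C) should give the trans pentaphenol (2S,3S)-6-bromo-2-(2,4-dihydroxyphenyl)-3-(3,5-dihydroxyphenyl)-2,3-dihydro-1-benzofuran-4-ol F3. Acetylation (Ac2O, pyridine, cat. DMAP) should give its pentaacetate F4. Heck coupling with 16 under the conditions of step 9 should give the hexaacetate of the target F5. Mild methanolysis (cat. K2CO3, MeOH, 0 °C, argon) then frees the phenols, and the route is rejoined at 18.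

Further compounds
F1 | step 8 | (2S,3R)-6-bromo-4-tert-butoxy-2-[2,4-bis(methoxymethoxy)phenyl]-3-[3,5-bis(methoxymethoxy)phenyl]-2,3-dihydro-1-benzofuran (enantiomer of 15) | Brc1cc(OC(C)(C)C)c2c(c1)O[C@H](c1ccc(OCOC)cc1OCOC)[C@@H]2c1cc(OCOC)cc(OCOC)c1
F2 | step 7 | N-(tert-butyldimethylsilyl)hydrazone of 11 | COCOc1cc(cc(OCOC)c1)C(=NN[Si](C)(C)C(C)(C)C)c1c(OCc2ccc(OCOC)cc2OCOC)cc(Br)cc1OC(C)(C)C
F3 | step 10 | (2S,3S)-6-bromo-2-(2,4-dihydroxyphenyl)-3-(3,5-dihydroxyphenyl)-2,3-dihydro-1-benzofuran-4-ol | Brc1cc(O)c2c(c1)O[C@H](c1ccc(O)cc1O)[C@H]2c1cc(O)cc(O)c1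
F4 | step 10 | pentaacetate of F3 | Brc1cc(OC(C)=O)c2c(c1)O[C@H](c1ccc(OC(C)=O)cc1OC(C)=O)[C@H]2c1cc(OC(C)=O)cc(OC(C)=O)c1
F5 | step 10 | hexaacetate of 18 | COc1cc(/C=C/c2cc(OC(C)=O)c3c(c2)O[C@H](c2ccc(OC(C)=O)cc2OC(C)=O)[C@H]3c2cc(OC(C)=O)cc(OC(C)=O)c2)ccc1OC(C)=O
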